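**Plan**
1. Retrosynthetic cuts: first the MOM helper on O5, then the aryl C6–C(=O) bond (aryllithium plus cinnamoyl Weinreb amide). Last come the O1–C2 and C2–C3 bonds of the pyran, so that the CMe2 carbon is excised and a benzofuran remains.
2. Forward order: the benzene ring and a five-membered O-ring are bought together as 4,6-dimethoxybenzofuran-3(2H)-one. Its C3 carbonyl is a helper that lets BCl3 distinguish the peri 4-OMe from the 6-OMe, and reduction/dehydration then removes it and aromatises the furan.
3. Key event: a one-carbon ring expansion from furan to 2H-pyran. Reductive lithiation opens O1–C2, the vinyl anion captures acetone, and acid recloses O1 onto CMe2, so CMe2 is inserted into the O1–C2 bond.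
4. Enabling feature: the O1–C2(sp2) enol-ether bond of the furan ring is conjugated through C3/C3a with the benzene ring and ends on an aryloxide leaving group (O1 on C7a). Furan C2=C3 becomes pyran C3=C4, and benzofuran O4/O6 map onto chromene O5/O7, so the linear annulation pattern is fixed in advance.
5. The chain is joined last at C6, the only C–H ortho to OMOM, and the MOM group is then removed.
6. Stereochemistry: there is no stereocentre. The E-enone is bought in with (E)-4-methoxycinnamic acid, and the cis ring alkene is inherited from the furan.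

Key step: step 4

Assumption: the target is achiral. The E-enone is the only stereochemical element to control, so no enantioselective step is required.

**Step 1**
Reactants: 1 4,6-dimethoxybenzofuran-3(2H)-one
Product: 3 4-hydroxy-6-methoxybenzofuran-3(2H)-one, via boron chelate 2 (not isolated)
Conditions: BCl3 (1.2 equiv), CH2Cl2, −78 → 0 °C; then H2O
Reagents that add atoms: none
Why: In this chelation-directed Lewis-acid aryl methyl ether cleavage, BCl3 bridges the C3 carbonyl oxygen and the peri 4-OMe oxygen in a six-membered chelate, so chloride should remove only that methyl group and leave the remote 6-OMe intact.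

**Step 2**
Reactants: 3 4-hydroxy-6-methoxybenzofuran-3(2H)-one
Product: 4 6-methoxy-4-(methoxymethoxy)benzofuran-3(2H)-one
Conditions: MOMCl, i-Pr2NEt, CH2Cl2, 0 °C → rt
Reagents that add atoms: chloromethyl methyl ether (MOMCl), COCCl
Why: This is O-alkylation (MOM protection) of the only free phenol under an amine base too weak to enolise the α-aryloxy ketone, and the MOM group later serves as the ortho-lithiation director.

**Step 3**
Reactants: 4 6-methoxy-4-(methoxymethoxy)benzofuran-3(2H)-one
Product: 7 6-methoxy-4-(methoxymethoxy)benzofuran, via benzylic alcohol 5 (not isolated), via benzylic mesylate 6 (not isolated)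
Conditions: NaBH4, MeOH/THF, 0 °C; crude, MsCl, Et3N, CH2Cl2, 0 °C → rt
Reagents that add atoms: none
Why: Borohydride 1,2-reduction of the aryl ketone is followed by mesylation and base-mediated elimination, which is driven by aromatisation to the furan, runs under basic conditions that spare the MOM ether, and destroys the transient carbinol stereocentre.

**Step 4**
Reactants: 7 6-methoxy-4-(methoxymethoxy)benzofuran
Product: 10 7-methoxy-5-(methoxymethoxy)-2,2-dimethyl-2H-chromene, via dilithio dianion 8 (not isolated), via Z-diol 9 (not isolated)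
Conditions: Li powder (excess), DTBB (5 mol %), THF, 0 °C; acetone, −78 °C; sat. aq NH4Cl; crude, PPTS (5 mol %), CH2Cl2, rt
Reagents that add atoms: acetone, CC(C)=O
Why: Two electron transfers from Li/DTBB into the styrene-like enol-ether π-system of 7 break the O1–C2(sp2) bond, because the charge leaves as an aryloxide, and give the (Z)-2-lithiovinyl phenoxide 8, whose cis geometry is inherited from the ring and held by O–Li coordination. The vinyllithium adds 1,2 to acetone, which places the CMe2 carbon on the former furan C2, and protonation gives the (Z)-diol 9. Mild acid ionises the tertiary allylic alcohol to an aryl-stabilised dimethylallyl cation, and the phenol oxygen closes the pyran at CMe2 (6-endo-trig capture of the allyl cation), so CMe2 ends up inserted into the former O1–C2 bond and the five-membered ring becomes six-membered. The closest known reaction type is the arene-catalysed reductive lithiation of the parent benzofuran with carbonyl trapping and acid cyclodehydration to 2H-chromenes. No stereocentre is formed, and the ring alkene can only be cis. The step needs cleavage of the vinyl C–O bond in preference to the aryl OMe and OMOM ethers, which is secured because the furan C2=C3 unit is the best electron acceptor at 0 °C and the resulting dianion resists further reduction.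

**Step 5**
Reactants: 11 (E)-4-methoxycinnamic acid
Product: 13 (E)-N-methoxy-3-(4-methoxyphenyl)-N-methylprop-2-enamide, via acyl imidazolide 12 (not isolated)
Conditions: CDI, CH2Cl2, rt; then MeNHOMe·HCl, rt
Reagents that add atoms: N,O-dimethylhydroxylamine hydrochloride, CNOC.Cl
Why: This is a CDI-mediated amide coupling (Weinreb amide synthesis) that activates only the carboxyl group and leaves the E-alkene untouched.

**Step 6**
Reactants: 10 7-methoxy-5-(methoxymethoxy)-2,2-dimethyl-2H-chromene; 13 (E)-N-methoxy-3-(4-methoxyphenyl)-N-methylprop-2-enamide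
Product: 16 (E)-1-[7-methoxy-5-(methoxymethoxy)-2,2-dimethyl-2H-chromen-6-yl]-3-(4-methoxyphenyl)prop-2-en-1-one, via aryllithium 14 (not isolated), via lithium hemiaminal 15 (not isolated)
Conditions: n-BuLi, THF, 0 °C; then 13, −78 → 0 °C; sat. aq NH4Cl
Reagents that add atoms: none
Why: Directed ortho-metalation is followed by Weinreb ketone synthesis, in which C6–H lies between OMOM and OMe and is the only position ortho to the stronger MOM director, the hard aryllithium should add 1,2, and the chelated adduct 15 blocks over-addition, so the E-enone is carried over unchanged.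

**Step 7**
Reactants: 16 (E)-1-[7-methoxy-5-(methoxymethoxy)-2,2-dimethyl-2H-chromen-6-yl]-3-(4-methoxyphenyl)prop-2-en-1-one
Product: 17 (E)-1-(5-hydroxy-7-methoxy-2,2-dimethyl-2H-chromen-6-yl)-3-(4-methoxyphenyl)prop-2-en-1-one
Conditions: conc. HCl (cat.), MeOH, 40 °C
Reagents that add atoms: none
Why: This acid-catalysed acetal exchange (MOM cleavage) is favoured by the hydrogen bond that forms to the neighbouring carbonyl and is mild enough to leave the chromene alkene and the E-enone untouched.

**Compound list**
1 | 4,6-dimethoxybenzofuran-3(2H)-one | O=C1COc2cc(OC)cc(OC)c12 | starting material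
2 | 4-(dichloroboryloxy)-6-methoxybenzofuran-3(2H)-one (boron chelate) | O=C1COc2cc(OC)cc(OB(Cl)Cl)c12 | intermediate
3 | 4-hydroxy-6-methoxybenzofuran-3(2H)-one | O=C1COc2cc(OC)cc(O)c12 | intermediate
4 | 6-methoxy-4-(methoxymethoxy)benzofuran-3(2H)-one | O=C1COc2cc(OC)cc(OCOC)c12 | intermediate
5 | 6-methoxy-4-(methoxymethoxy)-2,3-dihydrobenzofuran-3-ol (racemic) | OC1COc2cc(OC)cc(OCOC)c12 | intermediate
6 | 6-methoxy-4-(methoxymethoxy)-2,3-dihydrobenzofuran-3-yl methanesulfonate (racemic) | CS(=O)(=O)OC1COc2cc(OC)cc(OCOC)c12 | intermediate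
7 | 6-methoxy-4-(methoxymethoxy)benzofuran | COCOc1cc(OC)cc2occc12 | intermediate
8 | lithium 2-[(Z)-2-lithioethenyl]-5-methoxy-3-(methoxymethoxy)phenolate | [Li]Oc1cc(OC)cc(OCOC)c1/C=C\[Li] | intermediate
9 | 2-[(Z)-3-hydroxy-3-methylbut-1-en-1-yl]-5-methoxy-3-(methoxymethoxy)phenol | Oc1cc(OC)cc(OCOC)c1/C=C\C(C)(C)O | intermediate
10 | 7-methoxy-5-(methoxymethoxy)-2,2-dimethyl-2H-chromene | COCOc1cc(OC)cc2OC(C)(C)C=Cc12 | intermediate
11 | (E)-4-methoxycinnamic acid | COc1ccc(/C=C/C(=O)O)cc1 | starting material
12 | (E)-1-(1H-imidazol-1-yl)-3-(4-methoxyphenyl)prop-2-en-1-one | COc1ccc(/C=C/C(=O)n2ccnc2)cc1 | intermediate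
13 | (E)-N-methoxy-3-(4-methoxyphenyl)-N-methylprop-2-enamide | COc1ccc(/C=C/C(=O)N(C)OC)cc1 | intermediate
14 | [7-methoxy-5-(methoxymethoxy)-2,2-dimethyl-2H-chromen-6-yl]lithium | [Li]c1c(OC)cc2OC(C)(C)C=Cc2c1OCOC | intermediate
15 | lithium (E)-1-[methoxy(methyl)amino]-1-[7-methoxy-5-(methoxymethoxy)-2,2-dimethyl-2H-chromen-6-yl]-3-(4-methoxyphenyl)prop-2-en-1-olate (racemic) | COCOc1c(C(O[Li])(N(C)OC)/C=C/c2ccc(OC)cc2)c(OC)cc2OC(C)(C)C=Cc12 | intermediate
16 | (E)-1-[7-methoxy-5-(methoxymethoxy)-2,2-dimethyl-2H-chromen-6-yl]-3-(4-methoxyphenyl)prop-2-en-1-one | COCOc1c(C(=O)/C=C/c2ccc(OC)cc2)c(OC)cc2OC(C)(C)C=Cc12 | intermediate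
17 | (E)-1-(5-hydroxy-7-methoxy-2,2-dimethyl-2H-chromen-6-yl)-3-(4-methoxyphenyl)prop-2-en-1-one | COc1ccc(/C=C/C(=O)c2c(OC)cc3c(c2O)C=CC(C)(C)O3)cc1 | target

**Step count**
Total steps: 7. Longest linear sequence: 6 (steps 1, 2, 3, 4, 6, 7).

**Steps most likely to fail**

**Step 4.** Several processes could erode the ring expansion:
- reductive cleavage of the aryl OMOM or OMe ethers in competition with furan opening
- protonation of the vinyllithium through enolisation of acetone
- Z to E isomerisation of the vinyllithium, which would prevent ring closure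

The fallback sets out from 7 and returns at 10.
- Ozonolysis of the furan C2=C3 bond (O3, CH2Cl2, −78 °C; Me2S) would give 2-formyl-5-methoxy-3-(methoxymethoxy)phenyl formate F1.
- Methanolysis (K2CO3, MeOH) would give 2-hydroxy-4-methoxy-6-(methoxymethoxy)benzaldehyde F2.
- Addition of 2-methylprop-1-enylmagnesium bromide (2.2 equiv, THF) would give 2-(1-hydroxy-3-methylbut-2-en-1-yl)-5-methoxy-3-(methoxymethoxy)phenol F3.
- Cyclodehydration of F3 with catalytic PPTS, through the same allyl cation, would close the pyran to 10.

**Step 6.** Lithiation could be only partly regioselective (C8 in competition with C6). The hindered aryllithium could also add sluggishly or in conjugate fashion to the unsaturated amide.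

The fallback sets out from 10 and returns at 17.
- MOM cleavage (cat. HCl, MeOH) would give 7-methoxy-2,2-dimethyl-2H-chromen-5-ol F4.
- Magnesium-phenoxide-directed ortho-formylation (MgCl2, Et3N, paraformaldehyde, MeCN, reflux) can reach only C6, because the other ortho position is C4a. It would give 5-hydroxy-7-methoxy-2,2-dimethyl-2H-chromene-6-carbaldehyde F5.
- MeMgBr (2.2 equiv) would give 6-(1-hydroxyethyl)-7-methoxy-2,2-dimethyl-2H-chromen-5-ol F6.
- MnO2 oxidation would give 1-(5-hydroxy-7-methoxy-2,2-dimethyl-2H-chromen-6-yl)ethanone F7.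
- Claisen–Schmidt condensation with 4-methoxybenzaldehyde (KOH, EtOH) would deliver 17 directly with the E-enone.

**Step 1.** The two methyl ethers could be poorly discriminated, because the five-membered-ring ketone holds the peri oxygen further from the carbonyl than an acetophenone does. Over-demethylation could follow.

The fallback sets out from 1 and returns at 3.
- Exhaustive cleavage with excess BBr3 (CH2Cl2, −78 °C → rt) would give 4,6-dihydroxybenzofuran-3(2H)-one F8.
- The more acidic 6-OH, which is para to the carbonyl and not hydrogen-bonded, would then be methylated selectively with one equivalent of dimethyl sulfate and K2CO3 in acetone to give 3.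

**Further compounds**
F1 | step 4 | 2-formyl-5-methoxy-3-(methoxymethoxy)phenyl formate | O=COc1cc(OC)cc(OCOC)c1C=O
F2 | step 4 | 2-hydroxy-4-methoxy-6-(methoxymethoxy)benzaldehyde | O=Cc1c(O)cc(OC)cc1OCOC
F3 | step 4 | 2-(1-hydroxy-3-methylbut-2-en-1-yl)-5-methoxy-3-(methoxymethoxy)phenol (racemic) | CC(C)=CC(O)c1c(O)cc(OC)cc1OCOC
F4 | step 6 | 7-methoxy-2,2-dimethyl-2H-chromen-5-ol | Oc1cc(OC)cc2OC(C)(C)C=Cc12
F5 | step 6 | 5-hydroxy-7-methoxy-2,2-dimethyl-2H-chromene-6-carbaldehyde | O=Cc1c(OC)cc2OC(C)(C)C=Cc2c1O
F6 | step 6 | 6-(1-hydroxyethyl)-7-methoxy-2,2-dimethyl-2H-chromen-5-ol (racemic) | CC(O)c1c(OC)cc2OC(C)(C)C=Cc2c1O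
F7 | step 6 | 1-(5-hydroxy-7-methoxy-2,2-dimethyl-2H-chromen-6-yl)ethanone | CC(=O)c1c(OC)cc2OC(C)(C)C=Cc2c1O
F8 | step 1 | 4,6-dihydroxybenzofuran-3(2H)-one | O=C1COc2cc(O)cc(O)c12
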